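1. Locants as in 12-oxabicyclo[9.1.0]dodec-4-ene (C4 CO2H, C6 OBz, C7 CMe2, C1/C11 oxirane). Target ⇒ allyl ester/TBS ether 32; the 11-membered ring is closed last at C4=C5 by intramolecular Horner–Wadsworth–Emmons olefination of phosphonate aldehyde 30.
2. 30 ⇒ allyl diethylphosphonoacetate 26 + epoxy iodide 25 (C3–C4); the oxirane comes from reagent-controlled Shi epoxidation of the open-chain (E)-olefin 23.
3. 23 ⇒ alkyne 19 by Negishi carboalumination (C11 methyl, E geometry) and oxirane opening (C2, C3); 19 ⇒ iodide 15 + propargyl anion (C9–C10).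
4. Key C6–C7 bond: intermolecular asymmetric carbonyl allylation (Brown tert-prenylation) of aldehyde 5 with the prenylborane made from allene 8, which sets the carbinol stereocentre and the quaternary carbon of 11 together.
5. Ring order: oxirane first (step 11, acyclic), carbocycle second (step 16).

Assumption: every compound marked "starting material" is taken as purchasable; (+)-α-pinene of high optical purity is used. The sense of induction in steps 4 and 11 is assigned from the accepted models for these reagents, not from a precedent on these exact substrates.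

Step 1
Reactants: 1 (2Z)-but-2-ene-1,4-diol
Product: 3 (2Z)-1,4-bis[(4-methoxybenzyl)oxy]but-2-ene, via disodium (2Z)-but-2-ene-1,4-diolate 2 (not isolated)
Conditions: NaH, THF/DMF, 0 °C; then 4-methoxybenzyl chloride, Bu4NI (cat.), 0 °C → rt
Reagents that add atoms: 4-methoxybenzyl chloride, COc1ccc(CCl)cc1
Why: Williamson ether synthesis on both primary alkoxides gives a symmetric alkene that serves as two masked aldehyde units.

Step 2
Reactants: 3 (2Z)-1,4-bis[(4-methoxybenzyl)oxy]but-2-ene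
Product: 5 [(4-methoxybenzyl)oxy]acetaldehyde, via ozonide 4 (not isolated)
Conditions: O3, CH2Cl2, −78 °C (stopped at the first blue tint); then PPh3, −78 °C → rt
Reagents that add atoms: ozone, [O-][O+]=O
Why: Ozonolysis with reductive work-up cleaves the electron-rich alkene faster than the anisyl rings and gives two equivalents of the aldehyde, which is used fresh.

Step 3
Reactants: 6 (1R,5R)-(+)-α-pinene
Product: 7 (−)-diisopinocampheylborane
Conditions: BH3·SMe2, THF, 0 °C, 3 d; crystalline 7 collected under N2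
Reagents that add atoms: borane–dimethyl sulfide, C[S+](C)[BH3-]
Why: Hydroboration of two pinene molecules from the face anti to the gem-dimethyl bridge gives the dialkylborane, and slow equilibration/crystallisation raises its optical purity.

Step 4
Reactants: 7 (−)-diisopinocampheylborane, 8 3-methylbuta-1,2-diene, 5 [(4-methoxybenzyl)oxy]acetaldehyde
Product: 11 (2S)-1-[(4-methoxybenzyl)oxy]-3,3-dimethylpent-4-en-2-ol, via prenyldiisopinocampheylborane 9 (not isolated), via diisopinocampheylborinate ester 10 (not isolated)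
Conditions: 7 + 8, THF, −25 °C, 6 h; then 5, Et2O, −78 °C, 12 h; then NaOH, H2O2, 0 °C → rt
Reagents that add atoms: none
Why: Brown asymmetric allylboration (tert-prenylation): hydroboration of the allene gives the γ,γ-dimethylallylborane, which delivers its tertiary terminus through a closed chair (Zimmerman–Traxler) transition state to the Si face of the aldehyde under control of the (+)-α-pinene-derived ligands, creating the (S)-carbinol (C6 of the target) and the adjacent quaternary carbon in one intermolecular C–C bond formation.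

Step 5
Reactants: 11 (2S)-1-[(4-methoxybenzyl)oxy]-3,3-dimethylpent-4-en-2-ol
Product: 12 tert-butyl{[(2S)-1-[(4-methoxybenzyl)oxy]-3,3-dimethylpent-4-en-2-yl]oxy}dimethylsilane
Conditions: TBSOTf, 2,6-lutidine, CH2Cl2, 0 °C
Reagents that add atoms: tert-butyldimethylsilyl trifluoromethanesulfonate, CC(C)(C)[Si](C)(C)OS(=O)(=O)C(F)(F)F
Why: Silylation with the reactive silyl triflate protects the hindered neopentylic secondary alcohol without touching the stereocentre.

Step 6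
Reactants: 12 tert-butyl{[(2S)-1-[(4-methoxybenzyl)oxy]-3,3-dimethylpent-4-en-2-yl]oxy}dimethylsilane
Product: 14 (4S)-4-[(tert-butyldimethylsilyl)oxy]-5-[(4-methoxybenzyl)oxy]-3,3-dimethylpentan-1-ol, via B-alkyl-9-borabicyclo[3.3.1]nonane 13 (not isolated)
Conditions: 9-BBN, THF, 0 → 50 °C; then NaOH, H2O2, 0 °C → rt
Reagents that add atoms: hydrogen peroxide, OO
Why: Hydroboration–oxidation with the bulky borane is fully anti-Markovnikov on a vinyl group attached to a quaternary carbon and gives the primary alcohol.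

Step 7
Reactants: 14 (4S)-4-[(tert-butyldimethylsilyl)oxy]-5-[(4-methoxybenzyl)oxy]-3,3-dimethylpentan-1-ol
Product: 15 tert-butyl{[(2S)-5-iodo-1-[(4-methoxybenzyl)oxy]-3,3-dimethylpentan-2-yl]oxy}dimethylsilane
Conditions: I2, PPh3, imidazole, CH2Cl2, 0 °C → rt
Reagents that add atoms: iodine, II
Why: Garegg–Samuelsson (Appel-type) iodination converts the unhindered primary alcohol into the iodide under neutral conditions.

Step 8
Reactants: 15 tert-butyl{[(2S)-5-iodo-1-[(4-methoxybenzyl)oxy]-3,3-dimethylpentan-2-yl]oxy}dimethylsilane, 16 trimethyl(prop-1-yn-1-yl)silane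
Product: 18 tert-butyl{[(2S)-1-[(4-methoxybenzyl)oxy]-3,3-dimethyl-8-(trimethylsilyl)oct-7-yn-2-yl]oxy}dimethylsilane, via lithiated silylpropyne 17 (not isolated)
Conditions: 16, n-BuLi, THF, −78 → −20 °C; then 15, −78 °C → rt
Reagents that add atoms: none
Why: SN2 alkylation of the silyl-stabilised propargyllithium by the primary iodide gives the propargylic (not allenic) product and adds the three carbons C10, C11 and C1 of the target.

Step 9
Reactants: 18 tert-butyl{[(2S)-1-[(4-methoxybenzyl)oxy]-3,3-dimethyl-8-(trimethylsilyl)oct-7-yn-2-yl]oxy}dimethylsilane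
Product: 19 tert-butyl{[(2S)-1-[(4-methoxybenzyl)oxy]-3,3-dimethyloct-7-yn-2-yl]oxy}dimethylsilane
Conditions: K2CO3 (0.2 equiv), MeOH, rt
Reagents that add atoms: none
Why: Methoxide-mediated protodesilylation removes only the alkynyl silyl group and leaves the silyl ether intact.

Step 10
Reactants: 19 tert-butyl{[(2S)-1-[(4-methoxybenzyl)oxy]-3,3-dimethyloct-7-yn-2-yl]oxy}dimethylsilane, 20 oxirane
Product: 23 (3E,9S)-9-[(tert-butyldimethylsilyl)oxy]-10-[(4-methoxybenzyl)oxy]-4,8,8-trimethyldec-3-en-1-ol, via alkenyldimethylalane 21 (not isolated), via lithium alkenylalanate 22 (not isolated)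
Conditions: Me3Al, Cp2ZrCl2 (0.25 equiv), CH2Cl2, 0 °C → rt; volatiles removed; n-BuLi, hexane/THF, 0 °C; then 20, 0 °C → rt; aq. Rochelle salt
Reagents that add atoms: trimethylaluminium, C[Al](C)C
Why: Negishi zirconium-catalysed carboalumination adds methyl and aluminium syn across the terminal alkyne, so the trisubstituted olefin is formed only as the E isomer, and the derived alanate opens oxirane with retention of geometry.

Step 11
Reactants: 23 (3E,9S)-9-[(tert-butyldimethylsilyl)oxy]-10-[(4-methoxybenzyl)oxy]-4,8,8-trimethyldec-3-en-1-ol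
Product: 24 2-{(2S,3S)-3-[(5S)-5-[(tert-butyldimethylsilyl)oxy]-6-[(4-methoxybenzyl)oxy]-4,4-dimethylhexyl]-3-methyloxiran-2-yl}ethan-1-ol
Conditions: 1,2:4,5-di-O-isopropylidene-β-L-erythro-2,3-hexodiulo-2,6-pyranose (L-configured Shi ketone, C12H18O6, 0.3 equiv), KHSO5 (as 2KHSO5·KHSO4·K2SO4), K2CO3, Bu4NHSO4 (cat.), MeCN/CH2(OMe)2/aq. Na2B4O7–Na2EDTA, 0 °C
Reagents that add atoms: potassium peroxymonosulfate, [K+].[O-]S(=O)(=O)OO
Why: Shi asymmetric epoxidation: the chiral dioxirane attacks the (E)-trisubstituted olefin through a spiro transition state, and the L-configured ketone (enantiomer of the usual D-fructose catalyst) gives the (S,S)-oxirane under catalyst control, independent of the remote carbinol centre.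

Step 12
Reactants: 24 2-{(2S,3S)-3-[(5S)-5-[(tert-butyldimethylsilyl)oxy]-6-[(4-methoxybenzyl)oxy]-4,4-dimethylhexyl]-3-methyloxiran-2-yl}ethan-1-ol
Product: 25 tert-butyl{[(2S)-6-[(2S,3S)-3-(2-iodoethyl)-2-methyloxiran-2-yl]-1-[(4-methoxybenzyl)oxy]-3,3-dimethylhexan-2-yl]oxy}dimethylsilane
Conditions: I2, PPh3, imidazole, CH2Cl2, 0 °C, 30 min
Reagents that add atoms: iodine, II
Why: Garegg–Samuelsson iodination is buffered by imidazole, so the primary alcohol is exchanged for iodide while the trisubstituted oxirane survives.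

Step 13
Reactants: 25 tert-butyl{[(2S)-6-[(2S,3S)-3-(2-iodoethyl)-2-methyloxiran-2-yl]-1-[(4-methoxybenzyl)oxy]-3,3-dimethylhexan-2-yl]oxy}dimethylsilane, 26 prop-2-en-1-yl (diethoxyphosphoryl)acetate
Product: 28 prop-2-en-1-yl 4-{(2S,3S)-3-[(5S)-5-[(tert-butyldimethylsilyl)oxy]-6-[(4-methoxybenzyl)oxy]-4,4-dimethylhexyl]-3-methyloxiran-2-yl}-2-(diethoxyphosphoryl)butanoate, via sodium phosphonoacetate enolate 27 (not isolated)
Conditions: 26 (1.8 equiv), NaH (1.5 equiv), DMF, 0 °C → rt; then 25, 50 °C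
Reagents that add atoms: none
Why: SN2 C-alkylation of the soft, stabilised phosphonoacetate anion occurs at the primary iodide and not at the hindered oxirane; the new centre at C2 is a 1:1 mixture that is removed in the later olefination.

Step 14
Reactants: 28 prop-2-en-1-yl 4-{(2S,3S)-3-[(5S)-5-[(tert-butyldimethylsilyl)oxy]-6-[(4-methoxybenzyl)oxy]-4,4-dimethylhexyl]-3-methyloxiran-2-yl}-2-(diethoxyphosphoryl)butanoate
Product: 29 prop-2-en-1-yl 4-{(2S,3S)-3-[(5S)-5-[(tert-butyldimethylsilyl)oxy]-6-hydroxy-4,4-dimethylhexyl]-3-methyloxiran-2-yl}-2-(diethoxyphosphoryl)butanoate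
Conditions: DDQ, CH2Cl2/pH 7 phosphate buffer (10:1), 0 °C → rt
Reagents that add atoms: none
Why: Oxidative cleavage of the 4-methoxybenzyl ether by the quinone proceeds at neutral pH, so the oxirane, allyl ester, phosphonate and silyl ether are untouched.

Step 15
Reactants: 29 prop-2-en-1-yl 4-{(2S,3S)-3-[(5S)-5-[(tert-butyldimethylsilyl)oxy]-6-hydroxy-4,4-dimethylhexyl]-3-methyloxiran-2-yl}-2-(diethoxyphosphoryl)butanoate
Product: 30 prop-2-en-1-yl 4-{(2S,3S)-3-[(5S)-5-[(tert-butyldimethylsilyl)oxy]-4,4-dimethyl-6-oxohexyl]-3-methyloxiran-2-yl}-2-(diethoxyphosphoryl)butanoate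
Conditions: Dess–Martin periodinane, NaHCO3, CH2Cl2, 0 °C → rt; used at once
Reagents that add atoms: none
Why: Buffered Dess–Martin oxidation gives the α-silyloxy aldehyde without epimerisation, because the α-centre is flanked by a quaternary carbon and no base is present.

Step 16
Reactants: 30 prop-2-en-1-yl 4-{(2S,3S)-3-[(5S)-5-[(tert-butyldimethylsilyl)oxy]-4,4-dimethyl-6-oxohexyl]-3-methyloxiran-2-yl}-2-(diethoxyphosphoryl)butanoate
Product: 32 prop-2-en-1-yl (1S,4E,6R,11S)-6-[(tert-butyldimethylsilyl)oxy]-7,7,11-trimethyl-12-oxabicyclo[9.1.0]dodec-4-ene-4-carboxylate, via lithium phosphonate enolate 31 (not isolated)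
Conditions: LiCl, DBU, MeCN, 0.001 M (syringe-pump addition of 30 over 12 h), rt → 40 °C
Reagents that add atoms: none
Why: Intramolecular Horner–Wadsworth–Emmons olefination under Masamune–Roush conditions closes the 11-membered ring, and both the usual preference (ester trans to the β-substituent) and ring strain favour the (4E)-enoate, whose ring carbons are cis.

Step 17
Reactants: 32 prop-2-en-1-yl (1S,4E,6R,11S)-6-[(tert-butyldimethylsilyl)oxy]-7,7,11-trimethyl-12-oxabicyclo[9.1.0]dodec-4-ene-4-carboxylate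
Product: 33 prop-2-en-1-yl (1S,4E,6R,11S)-6-hydroxy-7,7,11-trimethyl-12-oxabicyclo[9.1.0]dodec-4-ene-4-carboxylate
Conditions: Bu4NF, THF, 0 °C → rt
Reagents that add atoms: none
Why: Fluoride-mediated desilylation frees the allylic alcohol, which cannot lactonise onto the ester because the two are trans across the olefin.

Step 18
Reactants: 33 prop-2-en-1-yl (1S,4E,6R,11S)-6-hydroxy-7,7,11-trimethyl-12-oxabicyclo[9.1.0]dodec-4-ene-4-carboxylate
Product: 34 prop-2-en-1-yl (1S,4E,6R,11S)-6-(benzoyloxy)-7,7,11-trimethyl-12-oxabicyclo[9.1.0]dodec-4-ene-4-carboxylate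
Conditions: benzoyl chloride, pyridine, DMAP (0.2 equiv), CH2Cl2, 0 °C → rt
Reagents that add atoms: benzoyl chloride, O=C(Cl)c1ccccc1
Why: DMAP-catalysed acylation benzoylates the hindered secondary alcohol with retention, since the C–O bond is not broken.

Step 19
Reactants: 34 prop-2-en-1-yl (1S,4E,6R,11S)-6-(benzoyloxy)-7,7,11-trimethyl-12-oxabicyclo[9.1.0]dodec-4-ene-4-carboxylate
Product: 35 (1S,4E,6R,11S)-6-(benzoyloxy)-7,7,11-trimethyl-12-oxabicyclo[9.1.0]dodec-4-ene-4-carboxylic acid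
Conditions: Pd(PPh3)4 (5 mol %), morpholine, THF, 0 °C → rt; pH 5 phosphate work-up
Reagents that add atoms: none
Why: Tsuji–Trost deallylation: zerovalent palladium ionises the unhindered allyl ester much faster than the neopentylic secondary allylic benzoate, and the neutral conditions spare the benzoate and the oxirane.

Compound list
1 | (2Z)-but-2-ene-1,4-diol | OC/C=C\CO | starting material
2 | disodium (2Z)-but-2-ene-1,4-diolate | [Na+].[Na+].[O-]C/C=C\C[O-] | intermediate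
3 | (2Z)-1,4-bis[(4-methoxybenzyl)oxy]but-2-ene | COc1ccc(COC/C=C\COCc2ccc(OC)cc2)cc1 | intermediate
4 | 3,5-bis{[(4-methoxybenzyl)oxy]methyl}-1,2,4-trioxolane (ozonide, cis/trans mixture) | COc1ccc(COCC2OOC(COCc3ccc(OC)cc3)O2)cc1 | intermediate
5 | [(4-methoxybenzyl)oxy]acetaldehyde | COc1ccc(COCC=O)cc1 | intermediate
6 | (1R,5R)-(+)-α-pinene | CC1=CC[C@@H]2C[C@H]1C2(C)C | starting material
7 | (−)-diisopinocampheylborane (from (+)-α-pinene) | [BH]([C@@H]1C[C@@H]2C[C@@H](C2(C)C)[C@H]1C)[C@@H]1C[C@@H]2C[C@@H](C2(C)C)[C@H]1C | intermediate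
8 | 3-methylbuta-1,2-diene | CC(C)=C=C | starting material
9 | B-(3-methylbut-2-en-1-yl)diisopinocampheylborane | CC(C)=CCB([C@@H]1C[C@@H]2C[C@@H](C2(C)C)[C@H]1C)[C@@H]1C[C@@H]2C[C@@H](C2(C)C)[C@H]1C | intermediate
10 | (2S)-1-[(4-methoxybenzyl)oxy]-3,3-dimethylpent-4-en-2-yl diisopinocampheylborinate | C=CC(C)(C)[C@@H](COCc1ccc(OC)cc1)OB([C@@H]1C[C@@H]2C[C@@H](C2(C)C)[C@H]1C)[C@@H]1C[C@@H]2C[C@@H](C2(C)C)[C@H]1C | intermediate
11 | (2S)-1-[(4-methoxybenzyl)oxy]-3,3-dimethylpent-4-en-2-ol | C=CC(C)(C)[C@H](O)COCc1ccc(OC)cc1 | intermediate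
12 | tert-butyl{[(2S)-1-[(4-methoxybenzyl)oxy]-3,3-dimethylpent-4-en-2-yl]oxy}dimethylsilane | C=CC(C)(C)[C@H](O[Si](C)(C)C(C)(C)C)COCc1ccc(OC)cc1 | intermediate
13 | 9-{(4S)-4-[(tert-butyldimethylsilyl)oxy]-5-[(4-methoxybenzyl)oxy]-3,3-dimethylpentyl}-9-borabicyclo[3.3.1]nonane | B1(CCC(C)(C)[C@H](O[Si](C)(C)C(C)(C)C)COCc3ccc(OC)cc3)C2CCCC1CCC2 | intermediate
14 | (4S)-4-[(tert-butyldimethylsilyl)oxy]-5-[(4-methoxybenzyl)oxy]-3,3-dimethylpentan-1-ol | OCCC(C)(C)[C@H](O[Si](C)(C)C(C)(C)C)COCc1ccc(OC)cc1 | intermediate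
15 | tert-butyl{[(2S)-5-iodo-1-[(4-methoxybenzyl)oxy]-3,3-dimethylpentan-2-yl]oxy}dimethylsilane | ICCC(C)(C)[C@H](O[Si](C)(C)C(C)(C)C)COCc1ccc(OC)cc1 | intermediate
16 | trimethyl(prop-1-yn-1-yl)silane | CC#C[Si](C)(C)C | starting material
17 | [3-(trimethylsilyl)prop-2-yn-1-yl]lithium | [Li]CC#C[Si](C)(C)C | intermediate
18 | tert-butyl{[(2S)-1-[(4-methoxybenzyl)oxy]-3,3-dimethyl-8-(trimethylsilyl)oct-7-yn-2-yl]oxy}dimethylsilane | C[Si](C)(C)C#CCCCC(C)(C)[C@H](O[Si](C)(C)C(C)(C)C)COCc1ccc(OC)cc1 | intermediate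
19 | tert-butyl{[(2S)-1-[(4-methoxybenzyl)oxy]-3,3-dimethyloct-7-yn-2-yl]oxy}dimethylsilane | C#CCCCC(C)(C)[C@H](O[Si](C)(C)C(C)(C)C)COCc1ccc(OC)cc1 | intermediate
20 | oxirane (ethylene oxide) | C1CO1 | starting material
21 | [(1E,7S)-7-[(tert-butyldimethylsilyl)oxy]-8-[(4-methoxybenzyl)oxy]-2,6,6-trimethyloct-1-en-1-yl]dimethylalane | C[Al](C)/C=C(\C)CCCC(C)(C)[C@H](O[Si](C)(C)C(C)(C)C)COCc1ccc(OC)cc1 | intermediate
22 | lithium butyl[(1E,7S)-7-[(tert-butyldimethylsilyl)oxy]-8-[(4-methoxybenzyl)oxy]-2,6,6-trimethyloct-1-en-1-yl]dimethylalanate | [Li+].CCCC[Al-](C)(C)/C=C(\C)CCCC(C)(C)[C@H](O[Si](C)(C)C(C)(C)C)COCc1ccc(OC)cc1 | intermediate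
23 | (3E,9S)-9-[(tert-butyldimethylsilyl)oxy]-10-[(4-methoxybenzyl)oxy]-4,8,8-trimethyldec-3-en-1-ol | OCC/C=C(\C)CCCC(C)(C)[C@H](O[Si](C)(C)C(C)(C)C)COCc1ccc(OC)cc1 | intermediate
24 | 2-{(2S,3S)-3-[(5S)-5-[(tert-butyldimethylsilyl)oxy]-6-[(4-methoxybenzyl)oxy]-4,4-dimethylhexyl]-3-methyloxiran-2-yl}ethan-1-ol | OCC[C@@H]1O[C@@]1(C)CCCC(C)(C)[C@H](O[Si](C)(C)C(C)(C)C)COCc2ccc(OC)cc2 | intermediate
25 | tert-butyl{[(2S)-6-[(2S,3S)-3-(2-iodoethyl)-2-methyloxiran-2-yl]-1-[(4-methoxybenzyl)oxy]-3,3-dimethylhexan-2-yl]oxy}dimethylsilane | ICC[C@@H]1O[C@@]1(C)CCCC(C)(C)[C@H](O[Si](C)(C)C(C)(C)C)COCc2ccc(OC)cc2 | intermediate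
26 | prop-2-en-1-yl (diethoxyphosphoryl)acetate | C=CCOC(=O)CP(=O)(OCC)OCC | starting material
27 | sodium enolate of prop-2-en-1-yl (diethoxyphosphoryl)acetate | [Na+].C=CCOC([O-])=CP(=O)(OCC)OCC | intermediate
28 | prop-2-en-1-yl 4-{(2S,3S)-3-[(5S)-5-[(tert-butyldimethylsilyl)oxy]-6-[(4-methoxybenzyl)oxy]-4,4-dimethylhexyl]-3-methyloxiran-2-yl}-2-(diethoxyphosphoryl)butanoate (both C2 epimers) | C=CCOC(=O)C(CC[C@@H]1O[C@@]1(C)CCCC(C)(C)[C@H](O[Si](C)(C)C(C)(C)C)COCc2ccc(OC)cc2)P(=O)(OCC)OCC | intermediate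
29 | prop-2-en-1-yl 4-{(2S,3S)-3-[(5S)-5-[(tert-butyldimethylsilyl)oxy]-6-hydroxy-4,4-dimethylhexyl]-3-methyloxiran-2-yl}-2-(diethoxyphosphoryl)butanoate (both C2 epimers) | C=CCOC(=O)C(CC[C@@H]1O[C@@]1(C)CCCC(C)(C)[C@H](O[Si](C)(C)C(C)(C)C)CO)P(=O)(OCC)OCC | intermediate
30 | prop-2-en-1-yl 4-{(2S,3S)-3-[(5S)-5-[(tert-butyldimethylsilyl)oxy]-4,4-dimethyl-6-oxohexyl]-3-methyloxiran-2-yl}-2-(diethoxyphosphoryl)butanoate (both C2 epimers) | C=CCOC(=O)C(CC[C@@H]1O[C@@]1(C)CCCC(C)(C)[C@H](O[Si](C)(C)C(C)(C)C)C=O)P(=O)(OCC)OCC | intermediate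
31 | lithium enolate of 30 | [Li+].C=CCOC([O-])=C(CC[C@@H]1O[C@@]1(C)CCCC(C)(C)[C@H](O[Si](C)(C)C(C)(C)C)C=O)P(=O)(OCC)OCC | intermediate
32 | prop-2-en-1-yl (1S,4E,6R,11S)-6-[(tert-butyldimethylsilyl)oxy]-7,7,11-trimethyl-12-oxabicyclo[9.1.0]dodec-4-ene-4-carboxylate | CC1(C)CCC[C@]2(C)O[C@H]2CC/C(C(=O)OCC=C)=C\[C@H]1O[Si](C)(C)C(C)(C)C | intermediate
33 | prop-2-en-1-yl (1S,4E,6R,11S)-6-hydroxy-7,7,11-trimethyl-12-oxabicyclo[9.1.0]dodec-4-ene-4-carboxylate | CC1(C)CCC[C@]2(C)O[C@H]2CC/C(C(=O)OCC=C)=C\[C@H]1O | intermediate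
34 | prop-2-en-1-yl (1S,4E,6R,11S)-6-(benzoyloxy)-7,7,11-trimethyl-12-oxabicyclo[9.1.0]dodec-4-ene-4-carboxylate | CC1(C)CCC[C@]2(C)O[C@H]2CC/C(C(=O)OCC=C)=C\[C@H]1OC(=O)c1ccccc1 | intermediate
35 | (1S,4E,6R,11S)-6-(benzoyloxy)-7,7,11-trimethyl-12-oxabicyclo[9.1.0]dodec-4-ene-4-carboxylic acid | CC1(C)CCC[C@]2(C)O[C@H]2CC/C(C(=O)O)=C\[C@H]1OC(=O)c1ccccc1 | target

Total step count: 19. Longest linear sequence: 18 (steps 1, 2 and 4–19; step 3 prepares the chiral borane).

Steps most likely to fail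

Step 16 (11-membered ring closure). The ring is strained, the aldehyde is hindered, dimerisation competes, and LiCl/DBU could attack the oxirane. Fallback: close the ring before the oxirane is present. Setting out from 23, Garegg–Samuelsson iodination gives tert-butyl{[(2S,7E)-10-iodo-1-[(4-methoxybenzyl)oxy]-3,3,7-trimethyldec-7-en-2-yl]oxy}dimethylsilane F1. Alkylation of the sodium enolate 27 with it gives prop-2-en-1-yl (5E,11S)-11-[(tert-butyldimethylsilyl)oxy]-2-(diethoxyphosphoryl)-12-[(4-methoxybenzyl)oxy]-6,10,10-trimethyldodec-5-enoate F2. DDQ then gives prop-2-en-1-yl (5E,11S)-11-[(tert-butyldimethylsilyl)oxy]-2-(diethoxyphosphoryl)-12-hydroxy-6,10,10-trimethyldodec-5-enoate F3, and Dess–Martin oxidation gives prop-2-en-1-yl (5E,11S)-11-[(tert-butyldimethylsilyl)oxy]-2-(diethoxyphosphoryl)-6,10,10-trimethyl-12-oxododec-5-enoate F4. High-dilution LiCl/DBU treatment forms the lithium enolate of that aldehyde F5, which cyclises to prop-2-en-1-yl (1E,3R,8E)-3-[(tert-butyldimethylsilyl)oxy]-4,4,8-trimethylcycloundeca-1,8-diene-1-carboxylate F6. Shi epoxidation with the same L-configured ketone then oxidises only the electron-rich ring olefin (not the enoate or the allyl group), and the route is rejoined at 32. The facial outcome on the macrocycle would have to be confirmed.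

Step 10 (one-pot carboalumination and oxirane opening). The alanate step is sensitive to residual Me3Al and zirconium species. Fallback: build C2–C3 by cross-coupling and hydroboration. Setting out from 19, the same carboalumination (alane 21) is quenched with I2 to give tert-butyl{[(2S,7E)-8-iodo-1-[(4-methoxybenzyl)oxy]-3,3,7-trimethyloct-7-en-2-yl]oxy}dimethylsilane F7. Suzuki–Miyaura coupling with potassium vinyltrifluoroborate (PdCl2(dppf), K2CO3, THF/H2O, 65 °C) gives tert-butyl{[(2S,7E)-1-[(4-methoxybenzyl)oxy]-3,3,7-trimethyldeca-7,9-dien-2-yl]oxy}dimethylsilane F8. 9-BBN adds only to the terminal vinyl group to give 9-[(3E,9S)-9-[(tert-butyldimethylsilyl)oxy]-10-[(4-methoxybenzyl)oxy]-4,8,8-trimethyldec-3-en-1-yl]-9-borabicyclo[3.3.1]nonane F9, and NaOH/H2O2 oxidation rejoins the route at 23.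

Step 4 (asymmetric tert-prenylation). The α-alkoxy aldehyde 5 hydrates and oligomerises easily, and the enantiomeric excess of the borane addition may fall short. Fallback: keep the allylation for the C–C bond but set the stereocentre by ketone reduction. Setting out from 5, prenylmagnesium chloride (THF, −78 °C, addition through its tertiary terminus) gives (±)-1-[(4-methoxybenzyl)oxy]-3,3-dimethylpent-4-en-2-ol F10. Dess–Martin oxidation gives 1-[(4-methoxybenzyl)oxy]-3,3-dimethylpent-4-en-2-one F11. Corey–Bakshi–Shibata reduction with (S)-1-methyl-3,3-diphenyltetrahydro-1H,3H-pyrrolo[1,2-c][1,3,2]oxazaborole (0.2 equiv) and BH3·SMe2 in toluene at −20 °C, with the tertiary alkyl group acting as the large substituent, should give the (S)-alcohol and rejoin the route at 11.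

Further compounds
F1 | step 16 | tert-butyl{[(2S,7E)-10-iodo-1-[(4-methoxybenzyl)oxy]-3,3,7-trimethyldec-7-en-2-yl]oxy}dimethylsilane | ICC/C=C(\C)CCCC(C)(C)[C@H](O[Si](C)(C)C(C)(C)C)COCc1ccc(OC)cc1
F2 | step 16 | prop-2-en-1-yl (5E,11S)-11-[(tert-butyldimethylsilyl)oxy]-2-(diethoxyphosphoryl)-12-[(4-methoxybenzyl)oxy]-6,10,10-trimethyldodec-5-enoate | C=CCOC(=O)C(CC/C=C(\C)CCCC(C)(C)[C@H](O[Si](C)(C)C(C)(C)C)COCc1ccc(OC)cc1)P(=O)(OCC)OCC
F3 | step 16 | prop-2-en-1-yl (5E,11S)-11-[(tert-butyldimethylsilyl)oxy]-2-(diethoxyphosphoryl)-12-hydroxy-6,10,10-trimethyldodec-5-enoate | C=CCOC(=O)C(CC/C=C(\C)CCCC(C)(C)[C@H](O[Si](C)(C)C(C)(C)C)CO)P(=O)(OCC)OCC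
F4 | step 16 | prop-2-en-1-yl (5E,11S)-11-[(tert-butyldimethylsilyl)oxy]-2-(diethoxyphosphoryl)-6,10,10-trimethyl-12-oxododec-5-enoate | C=CCOC(=O)C(CC/C=C(\C)CCCC(C)(C)[C@H](O[Si](C)(C)C(C)(C)C)C=O)P(=O)(OCC)OCC
F5 | step 16 | lithium enolate of F4 | [Li+].C=CCOC([O-])=C(CC/C=C(\C)CCCC(C)(C)[C@H](O[Si](C)(C)C(C)(C)C)C=O)P(=O)(OCC)OCC
F6 | step 16 | prop-2-en-1-yl (1E,3R,8E)-3-[(tert-butyldimethylsilyl)oxy]-4,4,8-trimethylcycloundeca-1,8-diene-1-carboxylate | CC1(C)CCC/C(C)=C/CC/C(C(=O)OCC=C)=C\[C@H]1O[Si](C)(C)C(C)(C)C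
F7 | step 10 | tert-butyl{[(2S,7E)-8-iodo-1-[(4-methoxybenzyl)oxy]-3,3,7-trimethyloct-7-en-2-yl]oxy}dimethylsilane | I/C=C(\C)CCCC(C)(C)[C@H](O[Si](C)(C)C(C)(C)C)COCc1ccc(OC)cc1
F8 | step 10 | tert-butyl{[(2S,7E)-1-[(4-methoxybenzyl)oxy]-3,3,7-trimethyldeca-7,9-dien-2-yl]oxy}dimethylsilane | C=C/C=C(\C)CCCC(C)(C)[C@H](O[Si](C)(C)C(C)(C)C)COCc1ccc(OC)cc1
F9 | step 10 | 9-[(3E,9S)-9-[(tert-butyldimethylsilyl)oxy]-10-[(4-methoxybenzyl)oxy]-4,8,8-trimethyldec-3-en-1-yl]-9-borabicyclo[3.3.1]nonane | B1(CC/C=C(\C)CCCC(C)(C)[C@H](O[Si](C)(C)C(C)(C)C)COCc3ccc(OC)cc3)C2CCCC1CCC2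
F10 | step 4 | (±)-1-[(4-methoxybenzyl)oxy]-3,3-dimethylpent-4-en-2-ol | C=CC(C)(C)C(O)COCc1ccc(OC)cc1
F11 | step 4 | 1-[(4-methoxybenzyl)oxy]-3,3-dimethylpent-4-en-2-one | C=CC(C)(C)C(=O)COCc1ccc(OC)cc1
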